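## Retrosynthetic overview

1. The ester is made last from rohitukine 16 and 3,4-dimethoxybenzoyl chloride 17. The pyranone ring of the chromone comes from C-acetylation, Claisen condensation and cyclodehydration on a 2,4,6-trimethoxyphenyl group (the masked phloroglucinol ring), followed by O-demethylation.
2. The cis C3–OH goes back to a C3 ketone (hydride anti to the C4 aryl group) and this to a C3 nitro group (Nef). The piperidine ring then comes in one operation from the acyclic γ-nitroaldehyde 5 (C3–C4–C5–C6) and N-methylmethanimine (N1–C2, from triazinane 6).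
3. Enabling feature: in the piperidine ring the oxygen-bearing C3 lies between C2, which is bound to N1, and the benzylic C4. With nitro in place of oxygen, C3 is an acidic carbon that attacks the imine carbon C2, while C6, the other neighbour of N1, sits three carbons along the chain as an aldehyde on which the same nitrogen closes.
4. C4 (R) comes from an enamine-catalysed Michael addition of acetaldehyde to nitroalkene 3, itself made from aldehyde 1 and nitromethane.
5. Ring order: benzene ring bought; piperidine ring (step 3); pyranone ring (step 7).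

Key step: step 3

Assumption: the prolinol silyl ether catalyst follows the usual enamine shielding model, so that the (R)-catalyst should give (R)-5. Compound 9 is drawn as the expected trans (3R,4R) isomer; its C3 epimer would serve equally, because C3 becomes trigonal in step 4.

## Route

Step 1
Reactants: 1 2,4,6-trimethoxybenzaldehyde; 2 nitromethane
Product: 3 (E)-1,3,5-trimethoxy-2-(2-nitrovinyl)benzene
Conditions: NH4OAc (0.5 equiv), MeNO2 (solvent), AcOH, 90 °C
Reagents that add atoms: none
Why: Henry (nitroaldol) condensation followed by dehydration, which should give the conjugated E-nitroalkene as the thermodynamic isomer.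

Step 2
Reactants: 3 (E)-1,3,5-trimethoxy-2-(2-nitrovinyl)benzene; 4 acetaldehyde
Product: 5 (R)-4-nitro-3-(2,4,6-trimethoxyphenyl)butanal
Conditions: (R)-α,α-diphenylprolinol trimethylsilyl ether (20 mol %), MeCHO (10 equiv), 1,4-dioxane, rt
Reagents that add atoms: none
Why: Enamine-catalysed asymmetric Michael addition, in which the acetaldehyde enamine should add to the nitroalkene face not shielded by the diphenyl(silyloxy)methyl group and so set the benzylic centre (the later C4) as R.

Step 3
Reactants: 5 (R)-4-nitro-3-(2,4,6-trimethoxyphenyl)butanal; 6 1,3,5-trimethyl-1,3,5-triazinane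
Product: 9 (3R,4R)-1-methyl-3-nitro-4-(2,4,6-trimethoxyphenyl)piperidine, via open-chain nitro amine 7 (not isolated), via cyclic hemiaminal 8 (not isolated)
Conditions: 6 (0.35 equiv, one equivalent of CH2=NMe), CH2Cl2, rt to 40 °C; then AcOH (3 equiv), NaBH(OAc)3 (2 equiv), 0 °C to rt
Reagents that add atoms: none
Why: Triazinane 6 dissociates to N-methylmethanimine, whose carbon (the later C2) is attacked by the nitronate carbon of 5 (the later C3) in a nitro-Mannich (aza-Henry) reaction to give 7, whose new secondary amine adds to the aldehyde carbon (the later C6) to give 8, which NaBH(OAc)3/AcOH should reduce through the cyclic iminium ion to 9. The closest known reaction type is the nitro-Mannich/cyclization cascade of γ-nitro carbonyl compounds with imines (hemiaminalization or lactamization), ended here by an iminium reduction of the reductive-amination type. The only ring closure is the N1–C6 bond, a 6-exo-trig attack of nitrogen on the aldehyde, while the C2–C3 bond is made between the two components. C4 is carried over unchanged from 5 because its hydrogen is not acidic, and the new C3 centre is under thermodynamic control through reversible nitronate formation and should settle trans (nitro and aryl both equatorial), which is of no consequence since step 4 makes C3 trigonal. The step needs single aminomethylation at the nitro carbon in preference to a second Mannich reaction there, to aminomethylation next to the aldehyde and to intermolecular nitroaldol reaction; the far higher acidity of the nitro α-hydrogens, the use of one equivalent of imine, the fast intramolecular capture of the amine by the aldehyde and the reversibility of the competing additions should secure it.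

Step 4
Reactants: 9 (3R,4R)-1-methyl-3-nitro-4-(2,4,6-trimethoxyphenyl)piperidine
Product: 10 (4R)-1-methyl-4-(2,4,6-trimethoxyphenyl)piperidin-3-one
Conditions: NaOMe (1.1 equiv), MeOH, 0 °C; then aq. TiCl3 (4 equiv), NH4OAc buffer (pH 5–6), 0 °C to rt; cold NaHCO3 work-up, crude ketone used at once
Reagents that add atoms: water, O
Why: Reductive Nef reaction, in which trivalent titanium reduces the nitronate to the N–H imine that hydrolyses to the ketone under weakly acidic conditions, which should leave the protonated tertiary amine and the benzylic centre alone.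

Step 5
Reactants: 10 (4R)-1-methyl-4-(2,4,6-trimethoxyphenyl)piperidin-3-one
Product: 11 (3S,4R)-1-methyl-4-(2,4,6-trimethoxyphenyl)piperidin-3-ol
Conditions: LiBH(sec-Bu)3 (1.3 equiv), THF, −78 °C; MeOH quench, acid–base extraction (no peroxide)
Reagents that add atoms: none
Why: Substrate-controlled ketone reduction, in which the bulky hydride attacks the chair with equatorial aryl group from the equatorial side, as with 2-arylcyclohexanones, and should give the axial alcohol cis to the aryl group (C3 = S).

Step 6
Reactants: 11 (3S,4R)-1-methyl-4-(2,4,6-trimethoxyphenyl)piperidin-3-ol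
Product: 13 1-{2-hydroxy-3-[(3S,4R)-3-hydroxy-1-methylpiperidin-4-yl]-4,6-dimethoxyphenyl}ethanone, via O-acetate 12 (not isolated)
Conditions: Ac2O (6 equiv), BF3·OEt2 (6 equiv), CH2Cl2, 0 °C to rt; aq. NaHCO3 work-up; then K2CO3 (cat.), MeOH, rt
Reagents that add atoms: acetic anhydride, CC(=O)OC(C)=O
Why: Friedel–Crafts acetylation at one of the two equivalent free ring positions with BF3-assisted cleavage of the methoxy group flanked by the acetyl and piperidinyl groups (chelation and relief of strain), after which methanolysis removes the acetate formed on the C3 hydroxyl.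

Step 7
Reactants: 13 1-{2-hydroxy-3-[(3S,4R)-3-hydroxy-1-methylpiperidin-4-yl]-4,6-dimethoxyphenyl}ethanone
Product: 15 8-[(3S,4R)-3-hydroxy-1-methylpiperidin-4-yl]-5,7-dimethoxy-2-methyl-4H-chromen-4-one, via 1,3-diketone 14 (not isolated)
Conditions: NaH (5 equiv), EtOAc (solvent), reflux; then conc. HCl, MeOH, 50 °C
Reagents that add atoms: ethyl acetate, CCOC(C)=O
Why: Crossed Claisen condensation of the methyl ketone enolate with ethyl acetate gives the 1,3-diketone, which should close the 2-methylpyranone ring by acid-catalysed 6-exo-trig attack of the ortho phenol on the terminal ketone and dehydration.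

Step 8
Reactants: 15 8-[(3S,4R)-3-hydroxy-1-methylpiperidin-4-yl]-5,7-dimethoxy-2-methyl-4H-chromen-4-one
Product: 16 rohitukine, 5,7-dihydroxy-8-[(3S,4R)-3-hydroxy-1-methylpiperidin-4-yl]-2-methyl-4H-chromen-4-one
Conditions: pyridine hydrochloride (excess), neat, 180 °C; NaHCO3 work-up
Reagents that add atoms: none
Why: Double aryl methyl ether cleavage by chloride attack (SN2) on the protonated ethers, conditions under which neither stereocentre has a pathway for epimerization.

Step 9
Reactants: 16 rohitukine; 17 3,4-dimethoxybenzoyl chloride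
Product: 19 chrotacumine D, (3S,4R)-4-(5,7-dihydroxy-2-methyl-4-oxo-4H-chromen-8-yl)-1-methylpiperidin-3-yl 3,4-dimethoxybenzoate, via bis-veratroate 18 (not isolated)
Conditions: 17 (3 equiv), Et3N, DMAP (cat.), CH2Cl2, 0 °C to rt; then MeOH, rt
Reagents that add atoms: none
Why: DMAP-catalysed acylation esterifies the secondary alcohol with retention, and the activated aryl ester formed on the acidic C7 phenol should then be removed selectively by amine-catalysed methanolysis, which leaves the hindered alkyl ester untouched.

## Compound list

1 | 2,4,6-trimethoxybenzaldehyde | COc1cc(OC)c(C=O)c(OC)c1 | starting material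
2 | nitromethane | C[N+](=O)[O-] | starting material
3 | (E)-1,3,5-trimethoxy-2-(2-nitrovinyl)benzene | COc1cc(OC)c(/C=C/[N+](=O)[O-])c(OC)c1 | intermediate
4 | acetaldehyde | CC=O | starting material
5 | (R)-4-nitro-3-(2,4,6-trimethoxyphenyl)butanal | O=CC[C@@H](C[N+](=O)[O-])c1c(OC)cc(OC)cc1OC | intermediate
6 | 1,3,5-trimethyl-1,3,5-triazinane | CN1CN(C)CN(C)C1 | starting material
7 | (3R)-5-(methylamino)-4-nitro-3-(2,4,6-trimethoxyphenyl)pentanal (C4 epimers) | CNCC([N+](=O)[O-])[C@H](CC=O)c1c(OC)cc(OC)cc1OC | intermediate
8 | (4R)-1-methyl-5-nitro-4-(2,4,6-trimethoxyphenyl)piperidin-2-ol (epimers at C2 and C5) | [O-][N+](=O)C1CN(C)C(O)C[C@@H]1c2c(OC)cc(OC)cc2OC | intermediate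
9 | (3R,4R)-1-methyl-3-nitro-4-(2,4,6-trimethoxyphenyl)piperidine | [O-][N+](=O)[C@H]1CN(C)CC[C@@H]1c2c(OC)cc(OC)cc2OC | intermediate
10 | (4R)-1-methyl-4-(2,4,6-trimethoxyphenyl)piperidin-3-one | O=C1CN(C)CC[C@@H]1c2c(OC)cc(OC)cc2OC | intermediate
11 | (3S,4R)-1-methyl-4-(2,4,6-trimethoxyphenyl)piperidin-3-ol | O[C@@H]1CN(C)CC[C@@H]1c2c(OC)cc(OC)cc2OC | intermediate
12 | (3S,4R)-4-(3-acetyl-2-hydroxy-4,6-dimethoxyphenyl)-1-methylpiperidin-3-yl acetate | CC(=O)O[C@@H]1CN(C)CC[C@@H]1c2c(O)c(C(C)=O)c(OC)cc2OC | intermediate
13 | 1-{2-hydroxy-3-[(3S,4R)-3-hydroxy-1-methylpiperidin-4-yl]-4,6-dimethoxyphenyl}ethanone | O[C@@H]1CN(C)CC[C@@H]1c2c(O)c(C(C)=O)c(OC)cc2OC | intermediate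
14 | 1-{2-hydroxy-3-[(3S,4R)-3-hydroxy-1-methylpiperidin-4-yl]-4,6-dimethoxyphenyl}butane-1,3-dione | O[C@@H]1CN(C)CC[C@@H]1c2c(O)c(C(=O)CC(C)=O)c(OC)cc2OC | intermediate
15 | 8-[(3S,4R)-3-hydroxy-1-methylpiperidin-4-yl]-5,7-dimethoxy-2-methyl-4H-chromen-4-one | O[C@@H]1CN(C)CC[C@@H]1c2c(OC)cc(OC)c3c(=O)cc(C)oc23 | intermediate
16 | rohitukine, 5,7-dihydroxy-8-[(3S,4R)-3-hydroxy-1-methylpiperidin-4-yl]-2-methyl-4H-chromen-4-one | O[C@@H]1CN(C)CC[C@@H]1c2c(O)cc(O)c3c(=O)cc(C)oc23 | intermediate
17 | 3,4-dimethoxybenzoyl chloride | COc1ccc(C(=O)Cl)cc1OC | starting material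
18 | (3S,4R)-4-[7-(3,4-dimethoxybenzoyloxy)-5-hydroxy-2-methyl-4-oxo-4H-chromen-8-yl]-1-methylpiperidin-3-yl 3,4-dimethoxybenzoate | COc1ccc(C(=O)O[C@@H]2CN(C)CC[C@@H]2c3c(OC(=O)c4ccc(OC)c(OC)c4)cc(O)c5c(=O)cc(C)oc35)cc1OC | intermediate
19 | chrotacumine D, (3S,4R)-4-(5,7-dihydroxy-2-methyl-4-oxo-4H-chromen-8-yl)-1-methylpiperidin-3-yl 3,4-dimethoxybenzoate | COc1ccc(C(=O)O[C@@H]2CN(C)CC[C@@H]2c2c(O)cc(O)c3c(=O)cc(C)oc23)cc1OC | target

## Step count and risks

Total steps: 9. Longest linear sequence: 9 steps (from 1 to 19).

Steps most likely to fail: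

1. Step 3. Ring closure may be overtaken by a second aminomethylation at the nitro carbon, by aminomethylation next to the aldehyde, or by intermolecular nitroaldol oligomerization of 5. The fallback replaces the aldehyde by an ester, so that ring closure becomes an irreversible lactamization of the known nitro-Mannich/lactamization type. It sets out from 5: chlorite oxidation (NaClO2, NaH2PO4, 2-methyl-2-butene, t-BuOH/H2O) should give (R)-4-nitro-3-(2,4,6-trimethoxyphenyl)butanoic acid F1. Esterification (MeOH, H2SO4 cat.) should give methyl (R)-4-nitro-3-(2,4,6-trimethoxyphenyl)butanoate F2. Reaction with triazinane 6 (MeOH, 65 °C) should give (4R,5R)-1-methyl-5-nitro-4-(2,4,6-trimethoxyphenyl)piperidin-2-one F3. Reduction of the lactam with BH3·SMe2 (THF, reflux; then MeOH/HCl), which leaves the aliphatic nitro group alone, comes back to the route at 9.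

2. Step 4. The benzylic centre may lose configuration by enolization of the newly formed ketone during the Nef reaction or its work-up. The fallback uses this lability instead of fighting it. It sets out from ketone 10 of eroded enantiomeric purity and hydrogenates it under dynamic kinetic resolution (H2, RuCl2(xylbinap)(daipen), KOt-Bu, i-PrOH), with the catalyst antipode that is matched to the (3S) carbinol chosen in a preliminary run with both antipodes. Both enantiomers of the equilibrating ketone should then converge on the cis alcohol, and the fallback comes back to the route at 11. It makes no new compound (none F0).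

3. Step 2. Conjugate addition at the di-ortho-substituted, electron-rich β-carbon of 3 may be too slow and be outpaced by self-aldol condensation of acetaldehyde. The fallback exchanges the polarity of the two partners. It sets out from 1: Wittig olefination with Ph3P=CHCHO (toluene, 80 °C) should give (E)-3-(2,4,6-trimethoxyphenyl)prop-2-enal F4. Iminium-catalysed Michael addition of nitromethane 2 ((R)-α,α-diphenylprolinol trimethylsilyl ether, PhCO2H, MeOH, rt) comes back to the route at 5.

Further compounds
F1 | step 3 | (R)-4-nitro-3-(2,4,6-trimethoxyphenyl)butanoic acid | OC(=O)C[C@@H](C[N+](=O)[O-])c1c(OC)cc(OC)cc1OC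
F2 | step 3 | methyl (R)-4-nitro-3-(2,4,6-trimethoxyphenyl)butanoate | COC(=O)C[C@@H](C[N+](=O)[O-])c1c(OC)cc(OC)cc1OC
F3 | step 3 | (4R,5R)-1-methyl-5-nitro-4-(2,4,6-trimethoxyphenyl)piperidin-2-one | [O-][N+](=O)[C@H]1CN(C)C(=O)C[C@@H]1c2c(OC)cc(OC)cc2OC
F0 | step 4 | none | none
F4 | step 2 | (E)-3-(2,4,6-trimethoxyphenyl)prop-2-enal | COc1cc(OC)c(/C=C/C=O)c(OC)c1
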